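**Assumption:** germacrane numbering is used (C1 ketone, C3–O–C10 ether bridge, C6 lactone oxygen, C8 ester). The target is (4Z,6R,7R,8R,10R). The catalyst antipodes named in steps 2 and 3 are those that the accepted models predict for the (R) centres; this has not been verified experimentally.

## Retrosynthetic overview

1. 29 ⇐ alcohol 26 + angelic acid 27 (ester C–O bond, made last).
2. 26 ⇐ bromo enal 22: CrCl2 allylation closes C6–C7 (ten-membered carbocycle), then the C6–O γ-lactone.
3. 22 ⇐ furanone 15: C7 aldehyde → Morita–Baylis–Hillman adduct → allylic bromide; C6 silyl ether → enal.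
4. 15 ⇐ lactone 8 + enyne 10: key C3–O bond by an alkynylative lactone-to-furanone ring transposition.
5. 8 ⇐ methyl pyruvate 4 + ketone 1 (C10 by bis(oxazoline)–copper aldol, C8 by transfer hydrogenation). Ring order: temporary butanolide → 3(2H)-furanone → ten-membered carbocycle → α-methylene γ-lactone.

## Route

**Step 1**
Reactants: 1 1,1-dimethoxypropan-2-one
Product: 3 [(3,3-dimethoxyprop-1-en-2-yl)oxy]trimethylsilane, via lithium enolate 2 (not isolated)
Conditions: LDA, THF, −78 °C; TMSCl, −78 → 0 °C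
Reagents that add atoms: chlorotrimethylsilane, C[Si](C)(C)Cl
Why: Kinetic deprotonation of the methyl ketone at its unhindered methyl group followed by O-silylation gives the less substituted silyl enol ether (regioselective enolisation, no stereocentre).

**Step 2**
Reactants: 3 [(3,3-dimethoxyprop-1-en-2-yl)oxy]trimethylsilane; 4 methyl pyruvate
Product: 6 methyl (2R)-2-hydroxy-5,5-dimethoxy-2-methyl-4-oxopentanoate, via silyl ether 5 (not isolated)
Conditions: Cu(OTf)2 (10 mol %), 2,2′-(propane-2,2-diyl)bis[(4R)-4-tert-butyl-4,5-dihydrooxazole] (11 mol %), THF, −78 °C; then 1 M HCl, THF, 0 °C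
Reagents that add atoms: none
Why: Catalytic enantioselective Mukaiyama aldol addition to a pyruvate ester: the pyruvate chelates the square-planar divalent copper–bis(oxazoline) complex through both carbonyls, the enol silane attacks the unshielded ketone face and sets C10 as (R), and dilute acid cleaves the transferred silyl group.

**Step 3**
Reactants: 6 methyl (2R)-2-hydroxy-5,5-dimethoxy-2-methyl-4-oxopentanoate
Product: 8 (3R,5R)-5-(dimethoxymethyl)-3-hydroxy-3-methyloxolan-2-one, via diol ester 7 (not isolated)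
Conditions: RuCl(p-cymene)[(R,R)-TsDPEN] (1 mol %), HCO2H/Et3N (5:2), EtOAc, 30 °C; then DBU (0.2 equiv), PhMe, 40 °C
Reagents that add atoms: none
Why: Noyori asymmetric transfer hydrogenation delivers hydride to the Si face of the activated α,α-dialkoxy ketone under catalyst control and sets C8 as (R) independently of C10, and the γ-hydroxy ester then closes to the butanolide (base-catalysed lactonisation), which ties up C1 and the C8 oxygen in one ring.

**Step 4**
Reactants: 9 (2Z)-3-methylpent-2-en-4-yn-1-ol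
Product: 10 triethyl{[(2Z)-3-methylpent-2-en-4-yn-1-yl]oxy}silane
Conditions: TESCl, imidazole, CH2Cl2, 0 °C
Reagents that add atoms: chlorotriethylsilane, CC[Si](CC)(CC)Cl
Why: Standard silylation of a primary alcohol; the Z-enyne (which carries C2–C6 and C15 in the correct geometry) is untouched.

**Step 5**
Reactants: 8 (3R,5R)-5-(dimethoxymethyl)-3-hydroxy-3-methyloxolan-2-one; 10 triethyl{[(2Z)-3-methylpent-2-en-4-yn-1-yl]oxy}silane
Product: 15 (2R)-2-[(2R)-2-hydroxy-3,3-dimethoxypropyl]-2-methyl-5-[(2Z)-4-(triethylsilyloxy)but-2-en-2-yl]furan-3(2H)-one, via lithium acetylide 11 (not isolated), via dilithium lactolate 12 (not isolated), via alkynyl lactol 13 (not isolated), via hydroxy ynone 14 (not isolated)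
Conditions: 10 (2.2 equiv), n-BuLi (2.1 equiv), THF, −78 °C; 8, −78 °C; AcOH, −78 °C, aqueous wash; crude in CH2Cl2, [(t-Bu)2(2-biphenylyl)P]Au(NCMe) SbF6 (2 mol %), 25 °C
Reagents that add atoms: none
Why: Proposed new method: an alkynylative ring transposition of an α-hydroxy γ-lactone into a 2,2-disubstituted 3(2H)-furanone, in which the acetylide adds once to the non-enolisable lactone (one equivalent serves as base for the tertiary hydroxyl, and the tetrahedral lactolate is stable at −78 °C), the protonated 2-alkynyl lactol 13 is in ring–chain equilibrium with α′-hydroxy ynone 14, and the π-acidic monovalent gold cation activates the alkyne for 5-endo-dig attack by the adjacent tertiary C10 hydroxyl, which forms the C3–O bond and the furanone ring, drains the equilibrium and releases the C8 hydroxyl without touching C8 or C10; the closest known reaction types are acetylide opening of lactones and the gold- or amine-mediated cycloisomerisation of isolated acyclic α′-hydroxy ynones, but a lactol has not been used as the latent hydroxy ynone nor the two hydroxyls differentiated in this way.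

**Step 6**
Reactants: 15 (2R)-2-[(2R)-2-hydroxy-3,3-dimethoxypropyl]-2-methyl-5-[(2Z)-4-(triethylsilyloxy)but-2-en-2-yl]furan-3(2H)-one
Product: 17 (2R)-3-{(2R)-2-methyl-3-oxo-5-[(2Z)-4-(triethylsilyloxy)but-2-en-2-yl]-2,3-dihydrofuran-2-yl}-2-(triethylsilyloxy)propanal, via lutidinium salt 16 (not isolated)
Conditions: TESOTf (3 equiv), 2,6-lutidine (4.5 equiv), CH2Cl2, −40 → 0 °C; then H2O
Reagents that add atoms: triethylsilyl trifluoromethanesulfonate, CC[Si](CC)(CC)OS(=O)(=O)C(F)(F)F; water, O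
Why: Fujioka-type chemoselective acetal cleavage: the silyl triflate silylates the C8 hydroxyl and ionises the dimethyl acetal, which is held as lutidinium salt 16 until water releases the aldehyde under nearly neutral conditions, so the primary silyl ether, the furanone and the Z-alkene survive.

**Step 7**
Reactants: 17 (2R)-3-{(2R)-2-methyl-3-oxo-5-[(2Z)-4-(triethylsilyloxy)but-2-en-2-yl]-2,3-dihydrofuran-2-yl}-2-(triethylsilyloxy)propanal; 18 methyl acrylate
Product: 19 methyl (4R)-3-hydroxy-2-methylidene-5-{(2R)-2-methyl-3-oxo-5-[(2Z)-4-(triethylsilyloxy)but-2-en-2-yl]-2,3-dihydrofuran-2-yl}-4-(triethylsilyloxy)pentanoate (both C3 epimers)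
Conditions: DABCO (1 equiv), 18 (15 equiv), MeOH (3 equiv), 25 °C, dark, 3 d
Reagents that add atoms: none
Why: Morita–Baylis–Hillman reaction: the DABCO–acrylate zwitterion adds to the activated α-silyloxy aldehyde and brings in C11–C13; the new carbinol (C7) is left as a mixture because it becomes sp2 in the next step.

**Step 8**
Reactants: 19 methyl (4R)-3-hydroxy-2-methylidene-5-{(2R)-2-methyl-3-oxo-5-[(2Z)-4-(triethylsilyloxy)but-2-en-2-yl]-2,3-dihydrofuran-2-yl}-4-(triethylsilyloxy)pentanoate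
Product: 20 methyl (2Z,4R)-2-(bromomethyl)-5-{(2R)-2-methyl-3-oxo-5-[(2Z)-4-(triethylsilyloxy)but-2-en-2-yl]-2,3-dihydrofuran-2-yl}-4-(triethylsilyloxy)pent-2-enoate
Conditions: NBS, Me2S, CH2Cl2, 0 → 25 °C
Reagents that add atoms: N-bromosuccinimide, O=C1CCC(=O)N1Br
Why: Corey–Kim-type bromination with allylic transposition (SN2′): bromide attacks the terminal methylene of the activated alcohol and gives the thermodynamically preferred (Z)-2-(bromomethyl)enoate, while both silyl ethers are inert.

**Step 9**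
Reactants: 20 methyl (2Z,4R)-2-(bromomethyl)-5-{(2R)-2-methyl-3-oxo-5-[(2Z)-4-(triethylsilyloxy)but-2-en-2-yl]-2,3-dihydrofuran-2-yl}-4-(triethylsilyloxy)pent-2-enoate
Product: 22 methyl (2Z,4R)-2-(bromomethyl)-5-{(2R)-2-methyl-3-oxo-5-[(2Z)-4-oxobut-2-en-2-yl]-2,3-dihydrofuran-2-yl}-4-(triethylsilyloxy)pent-2-enoate, via alkoxysulfonium chloride 21 (not isolated)
Conditions: (COCl)2, DMSO, CH2Cl2, −78 → −40 °C; Et3N, −78 → −30 °C, cold work-up
Reagents that add atoms: none
Why: Swern oxidation applied directly to a primary triethylsilyl ether: chlorodimethylsulfonium chloride exchanges only the unhindered primary silyl ether to alkoxysulfonium salt 21 (the secondary silyl ether is inert) and Et3N then gives the Z-enal at low temperature, so a free Z-allylic alcohol next to the furanone, which would cyclise to a furan, is never formed.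

**Step 10**
Reactants: 22 methyl (2Z,4R)-2-(bromomethyl)-5-{(2R)-2-methyl-3-oxo-5-[(2Z)-4-oxobut-2-en-2-yl]-2,3-dihydrofuran-2-yl}-4-(triethylsilyloxy)pent-2-enoate
Product: 26 (4Z,6R,7R,8R,10R)-8-hydroxy-1-oxo-3,10-epoxygermacra-2,4,11(13)-trien-12,6-olide, via allylchromium dichloride 23 (not isolated), via chromium alkoxide 24 (not isolated), via hydroxy ester 25 (not isolated)
Conditions: CrCl2 (8 equiv), THF, 25 °C, syringe pump to 2 mM; H2O; then TsOH·H2O (0.3 equiv), MeOH/CH2Cl2, 25 °C
Reagents that add atoms: none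
Why: Intramolecular Nozaki–Hiyama (Barbier-type) 2-(alkoxycarbonyl)allylation: divalent chromium converts the allylic bromide into allylchromium 23, which adds through C7 to the enal in a chair transition state (anti adduct, hence the trans-fused lactone), the C8 centre directing the C7 face with its silyloxy group inside and the ring tether outside, so that C6 (R) and C7 (R) are set and the ten-membered ring is closed, after which acid lactonises the C6 hydroxyl onto the ester and cleaves the secondary silyl ether (a silyloxy rather than an acyloxy group at C8 is used here to suppress 1,4-elimination of the allylmetal).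

**Step 11**
Reactants: 26 (4Z,6R,7R,8R,10R)-8-hydroxy-1-oxo-3,10-epoxygermacra-2,4,11(13)-trien-12,6-olide; 27 angelic acid
Product: 29 15-deoxybudlein A, via mixed anhydride 28 (not isolated)
Conditions: 27, 2,4,6-Cl3C6H2COCl, Et3N, PhMe, 25 °C; then 26, PhMe, 80 °C
Reagents that add atoms: none
Why: Yamaguchi esterification run without a nucleophilic catalyst: the C8 hydroxyl attacks the less hindered angeloyl carbonyl of mixed anhydride 28, and leaving out DMAP avoids angelate-to-tiglate isomerisation; no stereocentre changes.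

## Compound list

1 | 1,1-dimethoxypropan-2-one | CC(=O)C(OC)OC | starting material
2 | lithium 3,3-dimethoxyprop-1-en-2-olate | C=C(O[Li])C(OC)OC | intermediate
3 | [(3,3-dimethoxyprop-1-en-2-yl)oxy]trimethylsilane | C=C(O[Si](C)(C)C)C(OC)OC | intermediate
4 | methyl pyruvate (methyl 2-oxopropanoate) | CC(=O)C(=O)OC | starting material
5 | methyl (2R)-5,5-dimethoxy-2-methyl-4-oxo-2-(trimethylsilyloxy)pentanoate | COC(OC)C(=O)C[C@@](C)(O[Si](C)(C)C)C(=O)OC | intermediate
6 | methyl (2R)-2-hydroxy-5,5-dimethoxy-2-methyl-4-oxopentanoate | COC(OC)C(=O)C[C@@](C)(O)C(=O)OC | intermediate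
7 | methyl (2R,4R)-2,4-dihydroxy-5,5-dimethoxy-2-methylpentanoate | COC(OC)[C@H](O)C[C@@](C)(O)C(=O)OC | intermediate
8 | (3R,5R)-5-(dimethoxymethyl)-3-hydroxy-3-methyloxolan-2-one (hydroxyl cis to the 5-substituent) | COC(OC)[C@H]1C[C@@](C)(O)C(=O)O1 | intermediate
9 | (2Z)-3-methylpent-2-en-4-yn-1-ol | C#C/C(C)=C\CO | starting material
10 | triethyl{[(2Z)-3-methylpent-2-en-4-yn-1-yl]oxy}silane | C#C/C(C)=C\CO[Si](CC)(CC)CC | intermediate
11 | lithium acetylide of 10 | [Li]C#C/C(C)=C\CO[Si](CC)(CC)CC | intermediate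
12 | dilithium lactolate from 8 and 11 (anomer mixture) | COC(OC)[C@H]1C[C@@](C)(O[Li])C(O[Li])(C#C/C(C)=C\CO[Si](CC)(CC)CC)O1 | intermediate
13 | (3R,5R)-5-(dimethoxymethyl)-3-methyl-2-[(3Z)-3-methyl-5-(triethylsilyloxy)pent-3-en-1-yn-1-yl]oxolane-2,3-diol (anomer mixture) | COC(OC)[C@H]1C[C@@](C)(O)C(O)(C#C/C(C)=C\CO[Si](CC)(CC)CC)O1 | intermediate
14 | (2Z,7R,9R)-7,9-dihydroxy-10,10-dimethoxy-3,7-dimethyl-1-(triethylsilyloxy)dec-2-en-4-yn-6-one | COC(OC)[C@H](O)C[C@@](C)(O)C(=O)C#C/C(C)=C\CO[Si](CC)(CC)CC | intermediate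
15 | (2R)-2-[(2R)-2-hydroxy-3,3-dimethoxypropyl]-2-methyl-5-[(2Z)-4-(triethylsilyloxy)but-2-en-2-yl]furan-3(2H)-one | O=C1C=C(/C(C)=C\CO[Si](CC)(CC)CC)O[C@]1(C)C[C@@H](O)C(OC)OC | intermediate
16 | 1-[(2R)-1-methoxy-3-{(2R)-2-methyl-3-oxo-5-[(2Z)-4-(triethylsilyloxy)but-2-en-2-yl]-2,3-dihydrofuran-2-yl}-2-(triethylsilyloxy)propyl]-2,6-dimethylpyridinium triflate (C1 epimers) | O=C1C=C(/C(C)=C\CO[Si](CC)(CC)CC)O[C@]1(C)C[C@@H](O[Si](CC)(CC)CC)C(OC)[n+]2c(C)cccc2C.[O-]S(=O)(=O)C(F)(F)F | intermediate
17 | (2R)-3-{(2R)-2-methyl-3-oxo-5-[(2Z)-4-(triethylsilyloxy)but-2-en-2-yl]-2,3-dihydrofuran-2-yl}-2-(triethylsilyloxy)propanal | O=C1C=C(/C(C)=C\CO[Si](CC)(CC)CC)O[C@]1(C)C[C@@H](O[Si](CC)(CC)CC)C=O | intermediate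
18 | methyl acrylate | C=CC(=O)OC | starting material
19 | methyl (4R)-3-hydroxy-2-methylidene-5-{(2R)-2-methyl-3-oxo-5-[(2Z)-4-(triethylsilyloxy)but-2-en-2-yl]-2,3-dihydrofuran-2-yl}-4-(triethylsilyloxy)pentanoate (C3 epimers) | O=C1C=C(/C(C)=C\CO[Si](CC)(CC)CC)O[C@]1(C)C[C@@H](O[Si](CC)(CC)CC)C(O)C(=C)C(=O)OC | intermediate
20 | methyl (2Z,4R)-2-(bromomethyl)-5-{(2R)-2-methyl-3-oxo-5-[(2Z)-4-(triethylsilyloxy)but-2-en-2-yl]-2,3-dihydrofuran-2-yl}-4-(triethylsilyloxy)pent-2-enoate | O=C1C=C(/C(C)=C\CO[Si](CC)(CC)CC)O[C@]1(C)C[C@@H](O[Si](CC)(CC)CC)/C=C(\CBr)C(=O)OC | intermediate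
21 | alkoxydimethylsulfonium chloride of 20 (primary silyl ether replaced by O–SMe2+) | O=C1C=C(/C(C)=C\CO[S+](C)C)O[C@]1(C)C[C@@H](O[Si](CC)(CC)CC)/C=C(\CBr)C(=O)OC.[Cl-] | intermediate
22 | methyl (2Z,4R)-2-(bromomethyl)-5-{(2R)-2-methyl-3-oxo-5-[(2Z)-4-oxobut-2-en-2-yl]-2,3-dihydrofuran-2-yl}-4-(triethylsilyloxy)pent-2-enoate | O=C1C=C(/C(C)=C\C=O)O[C@]1(C)C[C@@H](O[Si](CC)(CC)CC)/C=C(\CBr)C(=O)OC | intermediate
23 | allylchromium dichloride from 22 (CrCl2 in place of Br) | O=C1C=C(/C(C)=C\C=O)O[C@]1(C)C[C@@H](O[Si](CC)(CC)CC)/C=C(\C[Cr](Cl)Cl)C(=O)OC | intermediate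
24 | dichlorochromium alkoxide of 25 | C=C(C(=O)OC)[C@H]1[C@H](O[Cr](Cl)Cl)/C=C(/C)C2=CC(=O)[C@@](C)(C[C@H]1O[Si](CC)(CC)CC)O2 | intermediate
25 | methyl (4Z)-6-hydroxy-1-oxo-8-(triethylsilyloxy)-3,10-epoxygermacra-2,4,11(13)-trien-12-oate; CIP descriptors 6R,7S,8R,10R, same spatial arrangement as 29 (the C7 descriptor changes because the silyl ether outranks the free carbinol) | C=C(C(=O)OC)[C@H]1[C@H](O)/C=C(/C)C2=CC(=O)[C@@](C)(C[C@H]1O[Si](CC)(CC)CC)O2 | intermediate
26 | (4Z,6R,7R,8R,10R)-8-hydroxy-1-oxo-3,10-epoxygermacra-2,4,11(13)-trien-12,6-olide | C=C1C(=O)O[C@@H]2/C=C(/C)C3=CC(=O)[C@@](C)(C[C@@H](O)[C@@H]12)O3 | intermediate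
27 | angelic acid, (2Z)-2-methylbut-2-enoic acid | C/C=C(/C)C(=O)O | starting material
28 | (2Z)-2-methylbut-2-enoic 2,4,6-trichlorobenzoic anhydride | C/C=C(/C)C(=O)OC(=O)c1c(Cl)cc(Cl)cc1Cl | intermediate
29 | 15-deoxybudlein A, (4Z,6R,7R,8R,10R)-8-angeloyloxy-1-oxo-3,10-epoxygermacra-2,4,11(13)-trien-12,6-olide | C=C1C(=O)O[C@@H]2/C=C(/C)C3=CC(=O)[C@@](C)(C[C@@H](OC(=O)/C(C)=C\C)[C@@H]12)O3 | target

## Step count and risks

Total steps: 11. Longest linear sequence: 10 (steps 1–3 and 5–11; step 4 is a one-step branch).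

**Step 10 (ring closure) is the most likely to fail.** The ten-membered ring may close in low yield, the C6/C7 configuration may come out wrong (cis-lactone or 7,8-syn), the allylchromium may undergo 1,4-elimination, or the lactone may migrate to the C8 oxygen once the silyl group is off. The fallback sets out from 19 and comes back at 25. Acetylation of 19 (Ac2O, pyridine) gives Morita–Baylis–Hillman acetate F6. The Swern conditions of step 9 convert its primary silyl ether into acetate enal F7. Pd(PPh3)4 (5 mol %) and InI in THF at high dilution ionise the allylic acetate to a π-allyl complex of palladium, which is reduced to an allylindium nucleophile (umpolung). This milder, less basic allylmetal adds through a cyclic transition state and gives hydroxy ester 25 after aqueous work-up. The acid treatment of step 10 then gives 26.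

**Step 5 (proposed new method) is the second risk.** The lactol may not open fast enough, the propargylic lactol may rearrange under the gold cation, or the free C8 hydroxyl may add to C3 to form a bicyclic ketal. The fallback uses known chemistry only; it sets out from 8 and comes back at 17. Lactone 8 is opened with MeNH(OMe)·HCl and i-PrMgCl to Weinreb amide F1. TESCl and imidazole silylate only the secondary hydroxyl to give silyl ether F2. Lithium acetylide 11 (2.2 equiv) gives the strictly acyclic α′-hydroxy ynone F3, which cannot form a lactol. The established gold-catalysed 5-endo-dig cycloisomerisation of such acyclic hydroxy ynones (same catalyst, CH2Cl2) gives furanone F4. The conditions of step 6 convert F4 through salt 16 into 17.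

**Step 7 (Morita–Baylis–Hillman reaction) is the third risk.** It may be slow on the hindered α-silyloxy aldehyde, and the long exposure to amine may epimerise C8 or erode the Z-alkene. The fallback sets out from 17 and comes back at 19. It replaces the reversible amine-catalysed manifold by an irreversible α-metalloacrylate addition. Methyl propiolate, DIBAL-H and N-methylmorpholine N-oxide in THF at 0 °C give vinylalane F5. F5 adds to 17 at −20 °C within hours, and Rochelle-salt work-up gives 19.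

## Further compounds

F1 | step 5 | (2R,4R)-2,4-dihydroxy-N,5,5-trimethoxy-N,2-dimethylpentanamide | COC(OC)[C@H](O)C[C@@](C)(O)C(=O)N(C)OC
F2 | step 5 | (2R,4R)-2-hydroxy-N,5,5-trimethoxy-N,2-dimethyl-4-(triethylsilyloxy)pentanamide | COC(OC)[C@H](O[Si](CC)(CC)CC)C[C@@](C)(O)C(=O)N(C)OC
F3 | step 5 | (2Z,7R,9R)-7-hydroxy-10,10-dimethoxy-3,7-dimethyl-1,9-bis(triethylsilyloxy)dec-2-en-4-yn-6-one | COC(OC)[C@H](O[Si](CC)(CC)CC)C[C@@](C)(O)C(=O)C#C/C(C)=C\CO[Si](CC)(CC)CC
F4 | step 5 | (2R)-2-[(2R)-3,3-dimethoxy-2-(triethylsilyloxy)propyl]-2-methyl-5-[(2Z)-4-(triethylsilyloxy)but-2-en-2-yl]furan-3(2H)-one | O=C1C=C(/C(C)=C\CO[Si](CC)(CC)CC)O[C@]1(C)C[C@@H](O[Si](CC)(CC)CC)C(OC)OC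
F5 | step 7 | [1-(methoxycarbonyl)ethenyl]bis(2-methylpropyl)aluminium | C=C(C(=O)OC)[Al](CC(C)C)CC(C)C
F6 | step 10 | methyl (4R)-3-acetoxy-2-methylidene-5-{(2R)-2-methyl-3-oxo-5-[(2Z)-4-(triethylsilyloxy)but-2-en-2-yl]-2,3-dihydrofuran-2-yl}-4-(triethylsilyloxy)pentanoate (C3 epimers) | O=C1C=C(/C(C)=C\CO[Si](CC)(CC)CC)O[C@]1(C)C[C@@H](O[Si](CC)(CC)CC)C(OC(C)=O)C(=C)C(=O)OC
F7 | step 10 | methyl (4R)-3-acetoxy-2-methylidene-5-{(2R)-2-methyl-3-oxo-5-[(2Z)-4-oxobut-2-en-2-yl]-2,3-dihydrofuran-2-yl}-4-(triethylsilyloxy)pentanoate (C3 epimers) | O=C1C=C(/C(C)=C\C=O)O[C@]1(C)C[C@@H](O[Si](CC)(CC)CC)C(OC(C)=O)C(=C)C(=O)OC
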